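**Retrosynthetic overview**
- Target ⇒ TIPS-protected (S)-allylic alcohol + tigloyl chloride (ester C–O bond); the aryl silyl ether is removed last.
- Key C2–C3 disconnection: C3 is used with reversed polarity, as the enantioenriched α-carbamoyloxy carbanion made from the homoprenyl carbamate with sBuLi/(+)-sparteine. C2 is the boron-bound carbon of a 1-arylvinyl boronic ester, itself a carbon nucleophile. The two are joined through a boron ate complex and a 1,2-metallate shift, and C–B oxidation gives the alcohol and the only stereocentre.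
- Vinyl boronic ester ⇒ aryl alkyne (α-hydroalumination, Al to B) ⇒ silylated salicylaldehyde (one-carbon homologation) ⇒ 2,4-dimethoxy-3-methylphenol (ortho-formylation) ⇒ 2,4-dimethoxy-3-methylbenzaldehyde (Dakin oxidation).
- No ring is formed in the route; the benzene ring comes with the starting aldehyde.

Target as read from the SMILES: (3S)-2-(2-hydroxy-3,5-dimethoxy-4-methylphenyl)-6-methylhepta-1,5-dien-3-yl (2E)-2-methylbut-2-enoate (CIP order at C3: O > C2 > C4 > H).
Assumption: 2,4-dimethoxy-3-methylbenzaldehyde, 4-methylpent-3-en-1-ol, tigloyl chloride and (+)-sparteine are taken as catalogue chemicals.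

**Step 1**
Reactants: 1 2,4-dimethoxy-3-methylbenzaldehyde
Product: 3 2,4-dimethoxy-3-methylphenol, via aryl formate 2 (not isolated)
Conditions: 30% aq. H2O2, cat. H2SO4, MeOH, rt
Reagents that add atoms: hydrogen peroxide, OO
Why: Dakin oxidation (Baeyer–Villiger-type aryl migration, favoured by the ortho and para methoxy groups) gives the formate, which is methanolysed in the same flask.

**Step 2**
Reactants: 3 2,4-dimethoxy-3-methylphenol
Product: 5 2-hydroxy-3,5-dimethoxy-4-methylbenzaldehyde, via salicyl alcohol 4 (not isolated)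
Conditions: MgCl2, Et3N, (CH2O)n, MeCN, reflux; then 1 M HCl
Reagents that add atoms: formaldehyde (as paraformaldehyde), C=O
Why: Casnati–Skattebøl ortho-formylation, in which the magnesium phenoxide delivers formaldehyde only to the one free ortho position and a second formaldehyde oxidises the hydroxymethyl intermediate by Oppenauer-type hydride transfer, MgCl2 and Et3N being returned unchanged on work-up.

**Step 3**
Reactants: 5 2-hydroxy-3,5-dimethoxy-4-methylbenzaldehyde
Product: 6 3,5-dimethoxy-4-methyl-2-[(triisopropylsilyl)oxy]benzaldehyde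
Conditions: NaH, THF/DMF, 0 °C; TIPSCl, rt
Reagents that add atoms: chlorotriisopropylsilane, CC(C)[Si](Cl)(C(C)C)C(C)C
Why: O-silylation of the sodium phenoxide masks the acidic phenol for the organometallic steps, the hindered TIPS ether being stable to base and removable with fluoride.

**Step 4**
Reactants: 6 3,5-dimethoxy-4-methyl-2-[(triisopropylsilyl)oxy]benzaldehyde
Product: 7 (2-ethynyl-4,6-dimethoxy-5-methylphenoxy)triisopropylsilane
Conditions: TMSCHN2, n-BuLi, THF, −78 °C; then 6, −78 °C to rt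
Reagents that add atoms: (trimethylsilyl)diazomethane, C[Si](C)(C)C=[N+]=[N-]
Why: Colvin rearrangement (addition of TMSC(Li)N2, Peterson-type loss of Me3SiOLi, loss of N2 and 1,2-hydride shift of the alkylidene carbene) gives the terminal alkyne under aprotic conditions that leave the aryl silyl ether intact.

**Step 5**
Reactants: 7 (2-ethynyl-4,6-dimethoxy-5-methylphenoxy)triisopropylsilane
Product: 9 2-{1-[3,5-dimethoxy-4-methyl-2-(triisopropylsilyloxy)phenyl]ethenyl}-4,4,5,5-tetramethyl-1,3,2-dioxaborolane, via vinylalane 8 (not isolated)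
Conditions: iBu2AlH, NiCl2(dppp) (3 mol %), THF, 0 °C to rt; then MeOBpin, 0 to 80 °C
Reagents that add atoms: 2-methoxy-4,4,5,5-tetramethyl-1,3,2-dioxaborolane (MeOBpin), COB1OC(C)(C)C(C)(C)O1
Why: nickel-catalysed α-selective hydroalumination of the terminal aryl alkyne (the dppp ligand places aluminium on the internal carbon) followed by aluminium-to-boron transmetalation gives the 1,1-disubstituted vinyl boronic ester.

**Step 6**
Reactants: 10 4-methylpent-3-en-1-ol
Product: 11 4-methylpent-3-en-1-yl N,N-diisopropylcarbamate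
Conditions: NaH, THF, 0 °C; iPr2NCOCl, reflux
Reagents that add atoms: N,N-diisopropylcarbamoyl chloride, CC(C)N(C(C)C)C(Cl)=O
Why: O-carbamoylation of the sodium alkoxide (acyl substitution) installs the group that directs the α-lithiation and later serves as the leaving group.

**Step 7 (key step)**
Reactants: 11 4-methylpent-3-en-1-yl N,N-diisopropylcarbamate (1.4 equiv); 9 2-{1-[3,5-dimethoxy-4-methyl-2-(triisopropylsilyloxy)phenyl]ethenyl}-4,4,5,5-tetramethyl-1,3,2-dioxaborolane
Product: 15 (3S)-2-[3,5-dimethoxy-4-methyl-2-(triisopropylsilyloxy)phenyl]-6-methylhepta-1,5-dien-3-ol, via lithiated carbamate 12 (not isolated), via boronate complex 13 (not isolated), via allylic boronic ester 14 (not isolated)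
Conditions: sBuLi, (+)-sparteine, Et2O, −78 °C, 5 h; then 9, −78 °C, 1 h; MgBr2·OEt2, −78 °C to reflux, 12 h; then 30% H2O2, 2 M NaOH, THF, 0 °C
Reagents that add atoms: hydrogen peroxide, OO
Why: Hoppe–Aggarwal lithiation–borylation, in which sBuLi/(+)-sparteine removes the pro-R proton next to the carbamate oxygen to give the configurationally stable (R)-α-oxy organolithium 12 (a carbanionic, reversed-polarity form of a carbon that is otherwise an electrophilic carbonyl carbon), this attacks the boron of 9 (also a carbon nucleophile) with retention, the 1-arylvinyl group then shifts from boron to carbon with inversion as the carbamate leaves (1,2-metallate rearrangement), and stereoretentive C–B oxidation gives the S alcohol, so the C2–C3 bond, the 1,1-disubstituted alkene and the stereocentre all come from one operation.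

**Step 8**
Reactants: 15 (3S)-2-[3,5-dimethoxy-4-methyl-2-(triisopropylsilyloxy)phenyl]-6-methylhepta-1,5-dien-3-ol; 16 (2E)-2-methylbut-2-enoyl chloride (tigloyl chloride)
Product: 17 (3S)-2-[3,5-dimethoxy-4-methyl-2-(triisopropylsilyloxy)phenyl]-6-methylhepta-1,5-dien-3-yl (2E)-2-methylbut-2-enoate
Conditions: pyridine, DMAP (cat.), CH2Cl2, 0 °C to rt
Reagents that add atoms: none
Why: DMAP-catalysed O-acylation of the secondary allylic alcohol with the acid chloride touches no bond at the stereocentre, so the S configuration is kept, and the E (tiglate) geometry is the thermodynamically stable one.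

**Step 9**
Reactants: 17 (3S)-2-[3,5-dimethoxy-4-methyl-2-(triisopropylsilyloxy)phenyl]-6-methylhepta-1,5-dien-3-yl (2E)-2-methylbut-2-enoate
Product: 18 (3S)-2-(2-hydroxy-3,5-dimethoxy-4-methylphenyl)-6-methylhepta-1,5-dien-3-yl (2E)-2-methylbut-2-enoate
Conditions: TBAF, AcOH, THF, 0 °C
Reagents that add atoms: none
Why: fluoride-mediated desilylation of the aryl silyl ether, buffered with AcOH so that the phenoxide is protonated at once and neither attacks nor takes over the allylic ester.

**Compound list**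
1 | 2,4-dimethoxy-3-methylbenzaldehyde | O=Cc1ccc(OC)c(C)c1OC | starting material
2 | 2,4-dimethoxy-3-methylphenyl formate | O=COc1ccc(OC)c(C)c1OC | intermediate
3 | 2,4-dimethoxy-3-methylphenol | COc1ccc(O)c(OC)c1C | intermediate
4 | 6-(hydroxymethyl)-2,4-dimethoxy-3-methylphenol (as its magnesium salt in the flask) | COc1cc(CO)c(O)c(OC)c1C | intermediate
5 | 2-hydroxy-3,5-dimethoxy-4-methylbenzaldehyde | COc1cc(C=O)c(O)c(OC)c1C | intermediate
6 | 3,5-dimethoxy-4-methyl-2-[(triisopropylsilyl)oxy]benzaldehyde | COc1cc(C=O)c(O[Si](C(C)C)(C(C)C)C(C)C)c(OC)c1C | intermediate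
7 | (2-ethynyl-4,6-dimethoxy-5-methylphenoxy)triisopropylsilane | C#Cc1cc(OC)c(C)c(OC)c1O[Si](C(C)C)(C(C)C)C(C)C | intermediate
8 | {1-[3,5-dimethoxy-4-methyl-2-(triisopropylsilyloxy)phenyl]ethenyl}diisobutylalumane | C=C([Al](CC(C)C)CC(C)C)c1cc(OC)c(C)c(OC)c1O[Si](C(C)C)(C(C)C)C(C)C | intermediate
9 | 2-{1-[3,5-dimethoxy-4-methyl-2-(triisopropylsilyloxy)phenyl]ethenyl}-4,4,5,5-tetramethyl-1,3,2-dioxaborolane | C=C(B1OC(C)(C)C(C)(C)O1)c2cc(OC)c(C)c(OC)c2O[Si](C(C)C)(C(C)C)C(C)C | intermediate
10 | 4-methylpent-3-en-1-ol | CC(C)=CCCO | starting material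
11 | 4-methylpent-3-en-1-yl N,N-diisopropylcarbamate | CC(C)=CCCOC(=O)N(C(C)C)C(C)C | intermediate
12 | (1R)-1-lithio-4-methylpent-3-en-1-yl N,N-diisopropylcarbamate (as its (+)-sparteine complex) | [Li][C@H](CC=C(C)C)OC(=O)N(C(C)C)C(C)C | intermediate
13 | lithium {(1R)-1-[(diisopropylcarbamoyl)oxy]-4-methylpent-3-en-1-yl}{1-[3,5-dimethoxy-4-methyl-2-(triisopropylsilyloxy)phenyl]ethenyl}(pinacolato)borate | [Li+].C=C(c1cc(OC)c(C)c(OC)c1O[Si](C(C)C)(C(C)C)C(C)C)[B-]2(OC(C)(C)C(C)(C)O2)[C@H](CC=C(C)C)OC(=O)N(C(C)C)C(C)C | intermediate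
14 | 2-{(3S)-2-[3,5-dimethoxy-4-methyl-2-(triisopropylsilyloxy)phenyl]-6-methylhepta-1,5-dien-3-yl}-4,4,5,5-tetramethyl-1,3,2-dioxaborolane | C=C(c1cc(OC)c(C)c(OC)c1O[Si](C(C)C)(C(C)C)C(C)C)[C@H](CC=C(C)C)B2OC(C)(C)C(C)(C)O2 | intermediate
15 | (3S)-2-[3,5-dimethoxy-4-methyl-2-(triisopropylsilyloxy)phenyl]-6-methylhepta-1,5-dien-3-ol | C=C(c1cc(OC)c(C)c(OC)c1O[Si](C(C)C)(C(C)C)C(C)C)[C@H](CC=C(C)C)O | intermediate
16 | (2E)-2-methylbut-2-enoyl chloride (tigloyl chloride) | C/C=C(\C)C(Cl)=O | starting material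
17 | (3S)-2-[3,5-dimethoxy-4-methyl-2-(triisopropylsilyloxy)phenyl]-6-methylhepta-1,5-dien-3-yl (2E)-2-methylbut-2-enoate | C=C(c1cc(OC)c(C)c(OC)c1O[Si](C(C)C)(C(C)C)C(C)C)[C@H](CC=C(C)C)OC(=O)/C(C)=C/C | intermediate
18 | (3S)-2-(2-hydroxy-3,5-dimethoxy-4-methylphenyl)-6-methylhepta-1,5-dien-3-yl (2E)-2-methylbut-2-enoate (CNP0152319.3) | C=C(c1cc(OC)c(C)c(OC)c1O)[C@H](CC=C(C)C)OC(=O)/C(C)=C/C | target

**Totals**
Total step count: 9. Longest linear sequence: 8 steps (steps 1, 2, 3, 4, 5, 7, 8, 9); step 6 is a one-step side branch.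

**Three steps most likely to fail**

Step 7 (key step). The α-arylvinyl boronic ester carries a bulky ortho silyloxy group, so ate-complex formation may be slow or reversible, the 1,2-shift may stall, and the er may erode. The fallback sets out from 11 and 6 and comes back at 15. The same lithiated carbamate 12 is added directly to the carbonyl carbon of aldehyde 6 at −78 °C (substitution with retention, cold AcOH quench) to give the carbinol (2S)-1-[3,5-dimethoxy-4-methyl-2-(triisopropylsilyloxy)phenyl]-1-hydroxy-5-methylhex-4-en-2-yl N,N-diisopropylcarbamate F4 as a mixture of C1 epimers. Dess–Martin periodinane then gives the ketone (2S)-1-[3,5-dimethoxy-4-methyl-2-(triisopropylsilyloxy)phenyl]-5-methyl-1-oxohex-4-en-2-yl N,N-diisopropylcarbamate F5. Non-basic Takai–Lombardo methylenation (Zn, CH2Br2, TiCl4, THF), chosen to avoid epimerising the α-centre, gives the allylic carbamate (3S)-2-[3,5-dimethoxy-4-methyl-2-(triisopropylsilyloxy)phenyl]-6-methylhepta-1,5-dien-3-yl N,N-diisopropylcarbamate F6. LiAlH4 in THF at reflux removes the carbamate to give alcohol 15.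

Step 5. The alkyne is electron-rich and ortho-substituted, so α versus β regiocontrol, competing deprotonation of the alkyne, and the Al-to-B transfer are uncertain. The fallback sets out from 6 and comes back at 9. MeMgBr (THF, −78 °C) gives the carbinol 1-[3,5-dimethoxy-4-methyl-2-(triisopropylsilyloxy)phenyl]ethan-1-ol F1. Dess–Martin periodinane gives the methyl ketone 1-[3,5-dimethoxy-4-methyl-2-(triisopropylsilyloxy)phenyl]ethan-1-one F2. KN(SiMe3)2 and PhNTf2 (THF, −78 °C) give the enol triflate 1-[3,5-dimethoxy-4-methyl-2-(triisopropylsilyloxy)phenyl]ethenyl trifluoromethanesulfonate F3. Miyaura borylation (B2pin2, PdCl2(PPh3)2, PPh3, KOPh, toluene, 50 °C) then gives 9.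

Step 8. The secondary allylic alcohol is hindered and the α,β-unsaturated acid chloride is sluggish, so the reaction may be slow or the acyl group may deconjugate through the vinylketene. The fallback sets out from 15 and comes back at 17. The alcohol is first esterified with the unhindered 2-(diethoxyphosphoryl)propanoic acid (DCC, DMAP, CH2Cl2) to give the phosphonate ester (3S)-2-[3,5-dimethoxy-4-methyl-2-(triisopropylsilyloxy)phenyl]-6-methylhepta-1,5-dien-3-yl 2-(diethoxyphosphoryl)propanoate F7. An E-selective Horner–Wadsworth–Emmons reaction with acetaldehyde (NaH, THF, 0 °C) then builds the tiglate on the oxygen to give 17.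

**Further compounds**
F1 | step 5 | 1-[3,5-dimethoxy-4-methyl-2-(triisopropylsilyloxy)phenyl]ethan-1-ol | CC(O)c1cc(OC)c(C)c(OC)c1O[Si](C(C)C)(C(C)C)C(C)C
F2 | step 5 | 1-[3,5-dimethoxy-4-methyl-2-(triisopropylsilyloxy)phenyl]ethan-1-one | CC(=O)c1cc(OC)c(C)c(OC)c1O[Si](C(C)C)(C(C)C)C(C)C
F3 | step 5 | 1-[3,5-dimethoxy-4-methyl-2-(triisopropylsilyloxy)phenyl]ethenyl trifluoromethanesulfonate | C=C(OS(=O)(=O)C(F)(F)F)c1cc(OC)c(C)c(OC)c1O[Si](C(C)C)(C(C)C)C(C)C
F4 | step 7 | (2S)-1-[3,5-dimethoxy-4-methyl-2-(triisopropylsilyloxy)phenyl]-1-hydroxy-5-methylhex-4-en-2-yl N,N-diisopropylcarbamate | OC(c1cc(OC)c(C)c(OC)c1O[Si](C(C)C)(C(C)C)C(C)C)[C@H](CC=C(C)C)OC(=O)N(C(C)C)C(C)C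
F5 | step 7 | (2S)-1-[3,5-dimethoxy-4-methyl-2-(triisopropylsilyloxy)phenyl]-5-methyl-1-oxohex-4-en-2-yl N,N-diisopropylcarbamate | O=C(c1cc(OC)c(C)c(OC)c1O[Si](C(C)C)(C(C)C)C(C)C)[C@H](CC=C(C)C)OC(=O)N(C(C)C)C(C)C
F6 | step 7 | (3S)-2-[3,5-dimethoxy-4-methyl-2-(triisopropylsilyloxy)phenyl]-6-methylhepta-1,5-dien-3-yl N,N-diisopropylcarbamate | C=C(c1cc(OC)c(C)c(OC)c1O[Si](C(C)C)(C(C)C)C(C)C)[C@H](CC=C(C)C)OC(=O)N(C(C)C)C(C)C
F7 | step 8 | (3S)-2-[3,5-dimethoxy-4-methyl-2-(triisopropylsilyloxy)phenyl]-6-methylhepta-1,5-dien-3-yl 2-(diethoxyphosphoryl)propanoate | C=C(c1cc(OC)c(C)c(OC)c1O[Si](C(C)C)(C(C)C)C(C)C)[C@H](CC=C(C)C)OC(=O)C(C)P(=O)(OCC)OCC
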